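**Plan** (target numbered as the cyclohexan-1-ol C1–C6; oxane atoms primed)

Retrosynthesis: O–Si off; C5–Cl and C4–Br traced through a bromonium ion, a trans-diaxial bromohydrin and an epoxide back to a C4=C5 alkene; oxane O1′–C6′ and C5′–Br cut (bromoetherification); C2′–CH3 and C2′–C3′ cut (two Grignard additions to a Weinreb amide); C4=C5 cut (ring-closing metathesis); C1–C2 cut (aldol).
Forward: acyclic syn-aldol adduct → cyclohexene (first ring, closed at C4–C5) → side chain on C2 → oxane (second ring, 6-endo bromoetherification) → halogens on C4/C5 → desilylation.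
Stereochemistry: C1/C2 from the (R)-benzyloxazolidinone syn-aldol; C2′ from Felkin–Anh addition of MeMgBr; C5′ from the chair-like bromoetherification; C4/C5 from epoxidation anti to the two cis ring substituents, then two stereospecific anti openings (epoxide, then bromonium with 1,2-shift of bromine).
Enabling feature: C4 (CHBr) and C5 (C(Cl)CH3) are adjacent, trans, and flanked by the CH2 groups C3 and C6. This is the retron of a trisubstituted C4=C5 alkene, and cutting it leaves an allyl arm on C2 and a methallyl arm on C1 of a syn-aldol, a 1,7-diene set up for six-ring metathesis.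

Key step: step 6

Remark: "lower face" means the face of the carbocycle that carries the C1 oxygen and the C2 side chain (they are cis), "upper face" the other one. Direct BrCl addition to the ring alkene is expected to run trans-diaxially with bromine on the upper face (the wrong C4/C5 pair), hence the route through the epoxide.

Step 1
Reactants: 1 (R)-4-benzyl-1,3-oxazolidin-2-one; 2 pent-4-enoyl chloride
Product: 3 (R)-4-benzyl-3-(pent-4-enoyl)-1,3-oxazolidin-2-one
Conditions: Et3N, DMAP (cat.), CH2Cl2, 0 °C to rt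
Reagents that add atoms: none
Why: N-acylation of the oxazolidinone by the acid chloride under nucleophilic catalysis; no stereocentre is touched.

Step 2
Reactants: 4 3-methylbut-3-en-1-ol
Product: 5 3-methylbut-3-enal
Conditions: Dess–Martin periodinane, CH2Cl2, 0 °C; filtered and used at once as a cold CH2Cl2 solution
Reagents that add atoms: none
Why: Dess–Martin oxidation of a primary alcohol under non-basic conditions, which should avoid migration of the β,γ-double bond into conjugation; the volatile aldehyde is not stored.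

Step 3
Reactants: 3 (R)-4-benzyl-3-(pent-4-enoyl)-1,3-oxazolidin-2-one; 5 3-methylbut-3-enal
Product: 7 (R)-4-benzyl-3-[(2R,3S)-3-hydroxy-5-methyl-2-(prop-2-en-1-yl)hex-5-enoyl]-1,3-oxazolidin-2-one, via boron enolate 6 (not isolated)
Conditions: n-Bu2BOTf, i-Pr2NEt, CH2Cl2, −78 to 0 °C; then 5, −78 to 0 °C; then pH 7 buffer, MeOH, 30% H2O2, 0 °C
Reagents that add atoms: none
Why: Evans syn-aldol reaction: the (Z)-boron enolate 6 reacts through a closed Zimmerman–Traxler chair on the enolate face opposite the benzyl group of the dipole-opposed auxiliary, which sets C2 (R) and C3 (S) of the acyl chain (the future ring carbons C2 and C1) syn to each other.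

Step 4
Reactants: 7 (R)-4-benzyl-3-[(2R,3S)-3-hydroxy-5-methyl-2-(prop-2-en-1-yl)hex-5-enoyl]-1,3-oxazolidin-2-one
Product: 8 (2R,3S)-3-hydroxy-N-methoxy-N,5-dimethyl-2-(prop-2-en-1-yl)hex-5-enamide
Conditions: MeNH(OMe)·HCl, AlMe3, CH2Cl2, −20 °C to rt
Reagents that add atoms: N,O-dimethylhydroxylamine hydrochloride, CNOC.Cl
Why: Transamidation of the N-acyloxazolidinone by the aluminium amide made from AlMe3 and the amine salt (Weinreb amide formation), helped by the free β-hydroxyl; the auxiliary is released and both stereocentres are untouched.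

Step 5
Reactants: 8 (2R,3S)-3-hydroxy-N-methoxy-N,5-dimethyl-2-(prop-2-en-1-yl)hex-5-enamide
Product: 9 (2R,3S)-3-[(tert-butyldimethylsilyl)oxy]-N-methoxy-N,5-dimethyl-2-(prop-2-en-1-yl)hex-5-enamide
Conditions: TBSOTf, 2,6-lutidine, CH2Cl2, −78 to 0 °C
Reagents that add atoms: tert-butyldimethylsilyl trifluoromethanesulfonate, CC(C)(C)[Si](C)(C)OS(=O)(=O)C(F)(F)F
Why: Silylation of the secondary alcohol with a silyl triflate; the bulky, non-chelating, non-directing ether is needed for steps 8, 10 and 12.

Step 6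
Reactants: 9 (2R,3S)-3-[(tert-butyldimethylsilyl)oxy]-N-methoxy-N,5-dimethyl-2-(prop-2-en-1-yl)hex-5-enamide
Product: 10 (1R,6S)-6-[(tert-butyldimethylsilyl)oxy]-N-methoxy-N,4-dimethylcyclohex-3-ene-1-carboxamide
Conditions: second-generation Grubbs catalyst (H2IMes)(PCy3)Cl2Ru=CHPh (5 mol %), CH2Cl2 (5 mM), 40 °C
Reagents that add atoms: none
Why: Ring-closing olefin metathesis by the Chauvin mechanism: the ruthenium benzylidene initiates at the monosubstituted allyl alkene of 9, the new alkylidene adds across the 1,1-disubstituted methallyl alkene to a ruthenacyclobutane, and cycloreversion releases the C3=C4 bond of 10 and, on turnover, ethene. The closest known reaction type is metathesis closure of a 1,7-diene with one mono- and one 1,1-disubstituted alkene to a 1-methylcyclohexene. The six-membered carbocycle is closed by intramolecular [2+2] cycloaddition and cycloreversion between the two inner alkene carbons, both of which become ring atoms; no other ring forms. No stereocentre is created: C1 and C6 come unchanged from the aldol, and the ring fixes them cis so that both substituents lie on one face of the new alkene. The step needs ring closure to win over acyclic diene oligomerization and over migration of the allyl double bond; the 1,7-spacing, the high dilution and the absence of a third alkene should secure this. The alkene delivered here is the precursor from which the two halogen-bearing centres are set by face-selective chemistry in steps 10–12.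

Step 7
Reactants: 10 (1R,6S)-6-[(tert-butyldimethylsilyl)oxy]-N-methoxy-N,4-dimethylcyclohex-3-ene-1-carboxamide; 11 5-bromo-2-methylpent-2-ene
Product: 13 1-{(1R,6S)-6-[(tert-butyldimethylsilyl)oxy]-4-methylcyclohex-3-en-1-yl}-5-methylhex-4-en-1-one, via Grignard reagent 12 (not isolated)
Conditions: 11, Mg, THF, rt; then 10, THF, 0 °C to rt; aq. NH4Cl
Reagents that add atoms: none
Why: Addition of a Grignard reagent to a Weinreb amide: the five-membered magnesium chelate of the tetrahedral adduct survives until work-up, so the ketone forms without over-addition and ring C1 is not enolized.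

Step 8
Reactants: 13 1-{(1R,6S)-6-[(tert-butyldimethylsilyl)oxy]-4-methylcyclohex-3-en-1-yl}-5-methylhex-4-en-1-one
Product: 14 (2S)-2-{(1R,6S)-6-[(tert-butyldimethylsilyl)oxy]-4-methylcyclohex-3-en-1-yl}-6-methylhept-5-en-2-ol
Conditions: MeMgBr, Et2O, −78 to −40 °C; aq. NH4Cl
Reagents that add atoms: methylmagnesium bromide, C[Mg]Br
Why: 1,2-Addition to the ketone under Felkin–Anh control: with ring carbon C6 (tertiary, carrying the axial silyloxy group) as the large α-substituent anti to the nucleophile, methyl should enter from the side of ring C2 and give the (S)-carbinol; the β-silyl ether does not chelate.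

Step 9
Reactants: 14 (2S)-2-{(1R,6S)-6-[(tert-butyldimethylsilyl)oxy]-4-methylcyclohex-3-en-1-yl}-6-methylhept-5-en-2-ol
Product: 15 tert-butyl({(1S,6R)-6-[(2S,5R)-5-bromo-2,6,6-trimethyloxan-2-yl]-3-methylcyclohex-3-en-1-yl}oxy)dimethylsilane
Conditions: TBCO, CH2Cl2, −20 to 0 °C
Reagents that add atoms: 2,4,4,6-tetrabromocyclohexa-2,5-dien-1-one (TBCO), O=C1C(Br)=CC(Br)(Br)C=C1Br
Why: Bromoetherification: Br+ transfer to the side-chain trisubstituted alkene and 6-endo Markovnikov capture of the tertiary carbon by the tertiary hydroxyl, through a chair-like transition state with bromine and the cyclohexenyl group equatorial and methyl axial, should give the (2S,5R)-oxane; the ring alkene, deactivated by the homoallylic silyloxy group and lacking a strain-free internal nucleophile, should be spared.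

Step 10
Reactants: 15 tert-butyl({(1S,6R)-6-[(2S,5R)-5-bromo-2,6,6-trimethyloxan-2-yl]-3-methylcyclohex-3-en-1-yl}oxy)dimethylsilane
Product: 16 tert-butyl({(1S,3S,4R,6R)-4-[(2S,5R)-5-bromo-2,6,6-trimethyloxan-2-yl]-1-methyl-7-oxabicyclo[4.1.0]heptan-3-yl}oxy)dimethylsilane (epoxide oxygen on the upper face)
Conditions: mCPBA, CH2Cl2, 0 °C
Reagents that add atoms: 3-chloroperoxybenzoic acid, OOC(=O)c1cccc(Cl)c1
Why: Prilezhaev epoxidation of the only remaining alkene; the peracid should approach the upper face because the pseudo-axial silyloxy group on C1 and the oxanyl group on C6 of 15 both lie on the lower face, and a silyl ether does not direct.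

Step 11
Reactants: 16 tert-butyl({(1S,3S,4R,6R)-4-[(2S,5R)-5-bromo-2,6,6-trimethyloxan-2-yl]-1-methyl-7-oxabicyclo[4.1.0]heptan-3-yl}oxy)dimethylsilane
Product: 17 (1R,2R,4S,5R)-2-bromo-5-[(2S,5R)-5-bromo-2,6,6-trimethyloxan-2-yl]-4-[(tert-butyldimethylsilyl)oxy]-2-methylcyclohexan-1-ol
Conditions: HBr (33% in AcOH, 1.1 equiv), CH2Cl2, −40 °C
Reagents that add atoms: hydrogen bromide, Br
Why: Acid-mediated epoxide opening by bromide at the tertiary carbon (Markovnikov) from the lower face, which is also the trans-diaxial (Fürst–Plattner) mode, so regio- and stereochemistry are matched: C2 receives bromine with inversion and C1 keeps its oxygen.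

Step 12
Reactants: 17 (1R,2R,4S,5R)-2-bromo-5-[(2S,5R)-5-bromo-2,6,6-trimethyloxan-2-yl]-4-[(tert-butyldimethylsilyl)oxy]-2-methylcyclohexan-1-ol
Product: 20 tert-butyl({(1S,2R,4S,5S)-4-bromo-2-[(2S,5R)-5-bromo-2,6,6-trimethyloxan-2-yl]-5-chloro-5-methylcyclohexyl}oxy)dimethylsilane, via chlorosulfite 18 (not isolated), via bromonium ion 19 (not isolated)
Conditions: SOCl2, pyridine, CH2Cl2, −20 °C to rt
Reagents that add atoms: thionyl chloride, O=S(Cl)Cl
Why: Deoxychlorination with neighbouring-group participation: the chlorosulfite 18 of the axial secondary alcohol ionizes with anti-periplanar assistance of the tertiary C–Br bond to the lower-face bromonium ion 19, and chloride should open 19 at the tertiary, more cationic carbon from the upper face, so bromine ends on C4 (S) and chlorine on C5 (S), trans and on the required faces.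

Step 13
Reactants: 20 tert-butyl({(1S,2R,4S,5S)-4-bromo-2-[(2S,5R)-5-bromo-2,6,6-trimethyloxan-2-yl]-5-chloro-5-methylcyclohexyl}oxy)dimethylsilane
Product: 21 (1S,2R,4S,5S)-4-bromo-2-[(2S,5R)-5-bromo-2,6,6-trimethyloxan-2-yl]-5-chloro-5-methylcyclohexan-1-ol
Conditions: HF·pyridine, THF, 0 °C to rt
Reagents that add atoms: none
Why: Fluoride cleavage of the silyl ether under mildly acidic, non-basic conditions that should leave the tertiary chloride, both secondary bromides and the oxane untouched; the product is the target.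

**Compound list**

1 | (R)-4-benzyl-1,3-oxazolidin-2-one | O=C1N[C@H](Cc2ccccc2)CO1 | starting material
2 | pent-4-enoyl chloride | C=CCCC(Cl)=O | starting material
3 | (R)-4-benzyl-3-(pent-4-enoyl)-1,3-oxazolidin-2-one | C=CCCC(=O)N1[C@H](Cc2ccccc2)COC1=O | intermediate
4 | 3-methylbut-3-en-1-ol | CC(=C)CCO | starting material
5 | 3-methylbut-3-enal | CC(=C)CC=O | intermediate
6 | (Z)-dibutylboron enolate of 3 | C=CC/C=C(\OB(CCCC)CCCC)N1[C@H](Cc2ccccc2)COC1=O | intermediate (not isolated)
7 | (R)-4-benzyl-3-[(2R,3S)-3-hydroxy-5-methyl-2-(prop-2-en-1-yl)hex-5-enoyl]-1,3-oxazolidin-2-one | C=CC[C@H]([C@@H](O)CC(C)=C)C(=O)N1[C@H](Cc2ccccc2)COC1=O | intermediate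
8 | (2R,3S)-3-hydroxy-N-methoxy-N,5-dimethyl-2-(prop-2-en-1-yl)hex-5-enamide | C=CC[C@H]([C@@H](O)CC(C)=C)C(=O)N(C)OC | intermediate
9 | (2R,3S)-3-[(tert-butyldimethylsilyl)oxy]-N-methoxy-N,5-dimethyl-2-(prop-2-en-1-yl)hex-5-enamide | C=CC[C@H]([C@@H](O[Si](C)(C)C(C)(C)C)CC(C)=C)C(=O)N(C)OC | intermediate
10 | (1R,6S)-6-[(tert-butyldimethylsilyl)oxy]-N-methoxy-N,4-dimethylcyclohex-3-ene-1-carboxamide | CC1=CC[C@H]([C@@H](O[Si](C)(C)C(C)(C)C)C1)C(=O)N(C)OC | intermediate
11 | 5-bromo-2-methylpent-2-ene | CC(C)=CCCBr | starting material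
12 | (4-methylpent-3-en-1-yl)magnesium bromide | CC(C)=CCC[Mg]Br | intermediate (not isolated)
13 | 1-{(1R,6S)-6-[(tert-butyldimethylsilyl)oxy]-4-methylcyclohex-3-en-1-yl}-5-methylhex-4-en-1-one | CC1=CC[C@H]([C@@H](O[Si](C)(C)C(C)(C)C)C1)C(=O)CCC=C(C)C | intermediate
14 | (2S)-2-{(1R,6S)-6-[(tert-butyldimethylsilyl)oxy]-4-methylcyclohex-3-en-1-yl}-6-methylhept-5-en-2-ol | CC1=CC[C@H]([C@@H](O[Si](C)(C)C(C)(C)C)C1)[C@@](C)(O)CCC=C(C)C | intermediate
15 | tert-butyl({(1S,6R)-6-[(2S,5R)-5-bromo-2,6,6-trimethyloxan-2-yl]-3-methylcyclohex-3-en-1-yl}oxy)dimethylsilane | CC1=CC[C@H]([C@@H](O[Si](C)(C)C(C)(C)C)C1)[C@]2(C)CC[C@@H](Br)C(C)(C)O2 | intermediate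
16 | tert-butyl({(1S,3S,4R,6R)-4-[(2S,5R)-5-bromo-2,6,6-trimethyloxan-2-yl]-1-methyl-7-oxabicyclo[4.1.0]heptan-3-yl}oxy)dimethylsilane | C[C@@]12O[C@@H]1C[C@H]([C@@H](O[Si](C)(C)C(C)(C)C)C2)[C@]3(C)CC[C@@H](Br)C(C)(C)O3 | intermediate
17 | (1R,2R,4S,5R)-2-bromo-5-[(2S,5R)-5-bromo-2,6,6-trimethyloxan-2-yl]-4-[(tert-butyldimethylsilyl)oxy]-2-methylcyclohexan-1-ol | C[C@]1(Br)[C@H](O)C[C@H]([C@@H](O[Si](C)(C)C(C)(C)C)C1)[C@]2(C)CC[C@@H](Br)C(C)(C)O2 | intermediate
18 | chlorosulfite of 17 (O-chlorosulfinyl ester at C1) | C[C@]1(Br)[C@H](OS(Cl)=O)C[C@H]([C@@H](O[Si](C)(C)C(C)(C)C)C1)[C@]2(C)CC[C@@H](Br)C(C)(C)O2 | intermediate (not isolated)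
19 | lower-face bromonium ion bridging the former C1 and C2 of 17, chloride salt | C[C@]12[Br+][C@H]1C[C@H]([C@@H](O[Si](C)(C)C(C)(C)C)C2)[C@]3(C)CC[C@@H](Br)C(C)(C)O3.[Cl-] | intermediate (not isolated)
20 | tert-butyl({(1S,2R,4S,5S)-4-bromo-2-[(2S,5R)-5-bromo-2,6,6-trimethyloxan-2-yl]-5-chloro-5-methylcyclohexyl}oxy)dimethylsilane | C[C@@]1(Cl)[C@@H](Br)C[C@H]([C@@H](O[Si](C)(C)C(C)(C)C)C1)[C@]2(C)CC[C@@H](Br)C(C)(C)O2 | intermediate
21 | (1S,2R,4S,5S)-4-bromo-2-[(2S,5R)-5-bromo-2,6,6-trimethyloxan-2-yl]-5-chloro-5-methylcyclohexan-1-ol | C[C@@]1(Cl)[C@@H](Br)C[C@H]([C@@H](O)C1)[C@]2(C)CC[C@@H](Br)C(C)(C)O2 | target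

**Step count and risks**

Total step count: 13. Longest linear sequence: 12 steps (steps 1 and 3–13, from 1); step 2 is a one-step side branch.

Steps most likely to fail:

1. Step 9. What may go wrong: bromonium formation at the ring alkene with transannular capture by the tertiary hydroxyl, 5-exo closure to an oxolane, or low facial selectivity at C5′. The fallback changes the order of events so that each electrophilic step meets a single alkene; it sets out from 10 and comes back at 20. mCPBA gives the epoxy amide (1R,3R,4S,6S)-4-[(tert-butyldimethylsilyl)oxy]-N-methoxy-N,6-dimethyl-7-oxabicyclo[4.1.0]heptane-3-carboxamide F1, and HBr opens it trans-diaxially to the bromohydrin amide F2. SOCl2/pyridine takes F2 through its chlorosulfite F3 and the bromonium ion F4 to the ring bromochloride amide F5 (the chemistry of steps 10–12 on a compound whose only alkene is the ring one). Grignard reagent 12 (THF, −20 °C) then converts F5 into the ketone F6, and MeMgBr (−78 °C, same Felkin–Anh sense as step 8) gives the tertiary alcohol F7. TBCO closes the oxane on F7, whose only alkene is the side-chain one, and gives 20.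

2. Step 12. What may go wrong: chloride capture at the secondary instead of the tertiary end of the bromonium ion (the trans-diaxial mode), and loss of a proton from the cation to give alkenes. The fallback replaces kinetic by thermodynamic control; it sets out from 17 and comes back at 20. The same reagents give, through 18 and 19, the trans-diaxial regioisomer tert-butyl({(1S,2R,4R,5R)-5-bromo-2-[(2S,5R)-5-bromo-2,6,6-trimethyloxan-2-yl]-4-chloro-5-methylcyclohexyl}oxy)dimethylsilane F8, alone or mixed with 20. The material is then heated (MeCN or toluene, 80 °C). Under these conditions vicinal trans-diaxial dihalides exchange places through the bromonium/chloride ion pair, each halogen staying on its own face, and the diequatorial isomer 20 should be favoured; any remaining F8 is separated and resubmitted.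

3. Step 8. What may go wrong: low facial selectivity in the addition to the ketone, and enolization with epimerization at ring C1. The fallback uses chelate control with the two carbon groups introduced in the reverse order; it sets out from 10 and comes back at 14. MeMgBr converts 10 into the methyl ketone 1-{(1R,6S)-6-[(tert-butyldimethylsilyl)oxy]-4-methylcyclohex-3-en-1-yl}ethan-1-one F9, and HF·pyridine removes the silyl group to give the hydroxy ketone F10. Grignard reagent 12 (3 equiv, THF, −78 °C) adds to the magnesium alkoxide chelate of F10 from the face opposite ring C2, which leads to the same (S)-carbinol in the diol F11. TBSOTf/2,6-lutidine at −78 °C silylates only the secondary hydroxyl and returns 14.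

Further compounds
F1 | step 9 | (1R,3R,4S,6S)-4-[(tert-butyldimethylsilyl)oxy]-N-methoxy-N,6-dimethyl-7-oxabicyclo[4.1.0]heptane-3-carboxamide | C[C@@]12O[C@@H]1C[C@H]([C@@H](O[Si](C)(C)C(C)(C)C)C2)C(=O)N(C)OC
F2 | step 9 | (1R,2S,4R,5R)-4-bromo-2-[(tert-butyldimethylsilyl)oxy]-5-hydroxy-N-methoxy-N,4-dimethylcyclohexane-1-carboxamide | C[C@]1(Br)[C@H](O)C[C@H]([C@@H](O[Si](C)(C)C(C)(C)C)C1)C(=O)N(C)OC
F3 | step 9 | chlorosulfite of F2 | C[C@]1(Br)[C@H](OS(Cl)=O)C[C@H]([C@@H](O[Si](C)(C)C(C)(C)C)C1)C(=O)N(C)OC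
F4 | step 9 | lower-face bromonium ion from F3, chloride salt | C[C@]12[Br+][C@H]1C[C@H]([C@@H](O[Si](C)(C)C(C)(C)C)C2)C(=O)N(C)OC.[Cl-]
F5 | step 9 | (1R,2S,4S,5S)-5-bromo-2-[(tert-butyldimethylsilyl)oxy]-4-chloro-N-methoxy-N,4-dimethylcyclohexane-1-carboxamide | C[C@@]1(Cl)[C@@H](Br)C[C@H]([C@@H](O[Si](C)(C)C(C)(C)C)C1)C(=O)N(C)OC
F6 | step 9 | 1-{(1R,2S,4S,5S)-5-bromo-2-[(tert-butyldimethylsilyl)oxy]-4-chloro-4-methylcyclohexyl}-5-methylhex-4-en-1-one | C[C@@]1(Cl)[C@@H](Br)C[C@H]([C@@H](O[Si](C)(C)C(C)(C)C)C1)C(=O)CCC=C(C)C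
F7 | step 9 | (2S)-2-{(1R,2S,4S,5S)-5-bromo-2-[(tert-butyldimethylsilyl)oxy]-4-chloro-4-methylcyclohexyl}-6-methylhept-5-en-2-ol | C[C@@]1(Cl)[C@@H](Br)C[C@H]([C@@H](O[Si](C)(C)C(C)(C)C)C1)[C@@](C)(O)CCC=C(C)C
F8 | step 12 | tert-butyl({(1S,2R,4R,5R)-5-bromo-2-[(2S,5R)-5-bromo-2,6,6-trimethyloxan-2-yl]-4-chloro-5-methylcyclohexyl}oxy)dimethylsilane | C[C@]1(Br)[C@H](Cl)C[C@H]([C@@H](O[Si](C)(C)C(C)(C)C)C1)[C@]2(C)CC[C@@H](Br)C(C)(C)O2
F9 | step 8 | 1-{(1R,6S)-6-[(tert-butyldimethylsilyl)oxy]-4-methylcyclohex-3-en-1-yl}ethan-1-one | CC1=CC[C@H]([C@@H](O[Si](C)(C)C(C)(C)C)C1)C(C)=O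
F10 | step 8 | 1-[(1R,6S)-6-hydroxy-4-methylcyclohex-3-en-1-yl]ethan-1-one | CC1=CC[C@H]([C@@H](O)C1)C(C)=O
F11 | step 8 | (2S)-2-[(1R,6S)-6-hydroxy-4-methylcyclohex-3-en-1-yl]-6-methylhept-5-en-2-ol | CC1=CC[C@H]([C@@H](O)C1)[C@@](C)(O)CCC=C(C)C
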